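**Plan**
Retrosynthesis cuts, in order: the two aryl O–Si bonds and the CO2Et → CH2OH change; the C6–CH2 bond of the ArCH2CH2Ar tether (B-alkyl Suzuki); the C4–C4a bond of the pyran ring; the side-chain C=C (Wittig on an aldehyde cut from a prenyl terminus); the aryl–O bond at the tertiary carbinol; the alkynol back to geraniol through its 2,3-epoxide.
Forward: geraniol → (2S,3S)-epoxide → (S)-tertiary propargylic alcohol → p-bromophenyl ether → E-enoate chain → pyran ring (the only ring made; both benzene rings are bought) → tether to the catechol ring → reduction, desilylation.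
Enabling feature: in the 2H-chromene, C4a is the arene carbon ortho to ring oxygen O1 (on C8a) and C2 is fully substituted, so C3=C4 can be carried as a terminal alkyne on C2 of an aryl propargyl ether. The O1-activated C4a then attacks the alkyne terminus (future C4) in a 6-endo-dig hydroarylation that touches none of the four bonds at C2.
Stereochemistry: the only stereocentre, C2 (S), is set by Sharpless epoxidation of geraniol and carried with its C–O bond intact through every later step (a thermal propargyl Claisen sequence, which breaks C2–O, is avoided). The E alkene comes from a stabilised Wittig ylide.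

Key step: step 7

Assumption: compounds 1, 6, 11 and 14 are taken as commercial, and the enantiomeric purity introduced in step 1 is carried through without a later enrichment.

**Step 1**
Reactants: 1 geraniol [(2E)-3,7-dimethylocta-2,6-dien-1-ol]
Product: 2 [(2S,3S)-3-methyl-3-(4-methylpent-3-en-1-yl)oxiran-2-yl]methanol
Conditions: Ti(OiPr)4 (5 mol %), L-(+)-diethyl tartrate (7 mol %), t-BuOOH, 4 Å MS, CH2Cl2, −20 °C
Reagents that add atoms: tert-butyl hydroperoxide CC(C)(C)OO
Why: Sharpless asymmetric epoxidation, in which the allylic hydroxyl binds the tetravalent titanium–tartrate complex so that only the 2,3-alkene is epoxidised and L-(+)-tartrate should deliver oxygen to the face giving the 2S,3S epoxide, which fixes the configuration of the future C2.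

**Step 2**
Reactants: 2 [(2S,3S)-3-methyl-3-(4-methylpent-3-en-1-yl)oxiran-2-yl]methanol
Product: 3 (2S,3R)-3-(chloromethyl)-2-methyl-2-(4-methylpent-3-en-1-yl)oxirane
Conditions: PPh3, CCl4, NaHCO3, reflux
Reagents that add atoms: carbon tetrachloride ClC(Cl)(Cl)Cl
Why: Appel chlorination of the primary alcohol under buffered neutral conditions leaves the epoxide and both stereocentres spatially unchanged (the descriptor of the CH carbon changes only through CIP priority).

**Step 3**
Reactants: 3 (2S,3R)-3-(chloromethyl)-2-methyl-2-(4-methylpent-3-en-1-yl)oxirane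
Product: 5 (3S)-3,7-dimethyloct-6-en-1-yn-3-ol, via dilithium alkynide alkoxide 4 (not isolated)
Conditions: n-BuLi (3.2 equiv), THF, −40 °C → rt; then H2O
Reagents that add atoms: none
Why: base-induced double elimination of a 2,3-epoxy chloride (deprotonation at CH2Cl with epoxide opening to a chlorovinyl alkoxide, then loss of HCl) is an established route from Sharpless epoxides to propargylic alcohols, and the C–O bond at the tertiary carbon is never broken, so its configuration is retained.

**Step 4**
Reactants: 5 (3S)-3,7-dimethyloct-6-en-1-yn-3-ol; 6 bis(4-bromophenyl)iodonium trifluoromethanesulfonate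
Product: 8 1-bromo-4-{[(3S)-3,7-dimethyloct-6-en-1-yn-3-yl]oxy}benzene, via sodium alkoxide 7 (not isolated)
Conditions: NaH, toluene, 0 °C → rt; then 6, rt
Reagents that add atoms: none
Why: metal-free O-arylation of a tertiary alkoxide by ligand coupling at a diaryl hypervalent iodine centre forms the aryl–O bond at oxygen, so the stereocentre is not involved and stays S, and room temperature excludes a propargyl Claisen rearrangement.

**Step 5**
Reactants: 8 1-bromo-4-{[(3S)-3,7-dimethyloct-6-en-1-yn-3-yl]oxy}benzene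
Product: 10 (4S)-4-(4-bromophenoxy)-4-methylhex-5-ynal, via secondary ozonide 9 (not isolated)
Conditions: O3 (about 1 equiv, dye end-point), CH2Cl2, −78 °C; then PPh3, −78 °C → rt
Reagents that add atoms: ozone [O-][O+]=O
Why: ozonolysis with reductive work-up, selective because the electron-rich trisubstituted alkene reacts far faster with ozone than the terminal alkyne or the bromoaryl ether; it removes the nucleophilic alkene before the gold step.

**Step 6**
Reactants: 10 (4S)-4-(4-bromophenoxy)-4-methylhex-5-ynal; 11 ethyl 2-(triphenyl-λ5-phosphanylidene)propanoate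
Product: 12 ethyl (2E,6S)-6-(4-bromophenoxy)-2,6-dimethyloct-2-en-7-ynoate
Conditions: CH2Cl2, rt
Reagents that add atoms: none
Why: Wittig olefination with a stabilised α-methyl ylide should give the E trisubstituted enoate, which sets the side-chain geometry and makes that alkene electron-poor for step 7.

**Step 7**
Reactants: 12 ethyl (2E,6S)-6-(4-bromophenoxy)-2,6-dimethyloct-2-en-7-ynoate
Product: 13 ethyl (2E)-5-[(2S)-6-bromo-2-methyl-2H-chromen-2-yl]-2-methylpent-2-enoate
Conditions: Ph3PAuNTf2 (3 mol %), CH2Cl2, 0 °C → rt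
Reagents that add atoms: none
Why: Cationic monovalent gold π-activates the terminal alkyne and the arene carbon ortho to the ether oxygen attacks the alkyne terminus anti to gold in a Friedel–Crafts manner, giving a Wheland/vinyl-gold intermediate that rearomatises and is protodeaurated to the C3=C4 alkene, so C4–C4a is the only new skeletal bond. The closest known reaction type is the gold- or platinum-catalysed intramolecular hydroarylation of aryl propargyl ethers to 2H-chromenes, which is established for 1,1-disubstituted propargyl ethers at room temperature. The pyran ring closes in the 6-endo-dig mode, the 5-exo-dig alternative (attack on the internal alkyne carbon) being disfavoured by the fully substituted propargylic carbon next to it. No stereocentre is created and C2 keeps its S configuration because none of its four bonds is cleaved, in contrast to a thermal propargyl Claisen sequence that breaks C2–O and passes through an achiral ortho-quinone methide. The step needs the arene, not the side-chain alkene, to act as nucleophile, which is secured by carrying that alkene as an electron-poor enoate unable to enter a 1,6-enyne cycloisomerisation, and the two ortho positions of the para-bromophenyl ring are equivalent so no regioisomer can arise. Ionisation of the tertiary propargylic C–O bond is held back by the acid-free catalyst, the low temperature and the inductively deactivating bromine.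

**Step 8**
Reactants: 14 2,3-dihydroxybenzaldehyde
Product: 15 2,3-bis[(triisopropylsilyl)oxy]benzaldehyde
Conditions: i-Pr3SiOTf (2.4 equiv), 2,6-lutidine, CH2Cl2, 0 °C → rt
Reagents that add atoms: triisopropylsilyl trifluoromethanesulfonate CC(C)[Si](C(C)C)(C(C)C)OS(=O)(=O)C(F)(F)F
Why: silylation of both phenols with a reactive silyl triflate; triisopropylsilyl aryl ethers are chosen because they should withstand the aqueous base of step 10 and the hydride of step 11 and leave with fluoride at the end.

**Step 9**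
Reactants: 15 2,3-bis[(triisopropylsilyl)oxy]benzaldehyde
Product: 16 1-ethenyl-2,3-bis[(triisopropylsilyl)oxy]benzene
Conditions: Ph3PCH3Br, n-BuLi, THF, 0 °C; then 15, 0 °C → rt
Reagents that add atoms: methyltriphenylphosphonium bromide C[P+](c1ccccc1)(c1ccccc1)c1ccccc1.[Br-]
Why: Wittig methylenation of an aryl aldehyde with the preformed non-stabilised ylide gives the styrene without touching the silyl ethers.

**Step 10**
Reactants: 13 ethyl (2E)-5-[(2S)-6-bromo-2-methyl-2H-chromen-2-yl]-2-methylpent-2-enoate; 16 1-ethenyl-2,3-bis[(triisopropylsilyl)oxy]benzene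
Product: 18 ethyl (2E)-5-[(2S)-6-(2-{2,3-bis[(triisopropylsilyl)oxy]phenyl}ethyl)-2-methyl-2H-chromen-2-yl]-2-methylpent-2-enoate, via B-alkyl-9-BBN 17 (not isolated)
Conditions: 16 (slight excess over borane), 9-BBN-H, THF, rt; then 13, PdCl2(dppf) (5 mol %), aq. K3PO4, DMF, 50 °C
Reagents that add atoms: none
Why: anti-Markovnikov hydroboration of the terminal styrene followed by B-alkyl Suzuki–Miyaura coupling at the C6–Br bond (zerovalent palladium formed from the divalent precatalyst) builds the saturated CH2–CH2 tether directly, so no alkene has to be hydrogenated in the presence of the chromene and enoate double bonds.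

**Step 11**
Reactants: 18 ethyl (2E)-5-[(2S)-6-(2-{2,3-bis[(triisopropylsilyl)oxy]phenyl}ethyl)-2-methyl-2H-chromen-2-yl]-2-methylpent-2-enoate
Product: 19 (2E)-5-[(2S)-6-(2-{2,3-bis[(triisopropylsilyl)oxy]phenyl}ethyl)-2-methyl-2H-chromen-2-yl]-2-methylpent-2-en-1-ol
Conditions: i-Bu2AlH (2.5 equiv), CH2Cl2, −78 °C; aq. potassium sodium tartrate work-up
Reagents that add atoms: none
Why: 1,2-reduction of the α,β-unsaturated ester by the aluminium hydride gives the E allylic alcohol with the alkene geometry, chromene and aryl silyl ethers unchanged.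

**Step 12**
Reactants: 19 (2E)-5-[(2S)-6-(2-{2,3-bis[(triisopropylsilyl)oxy]phenyl}ethyl)-2-methyl-2H-chromen-2-yl]-2-methylpent-2-en-1-ol
Product: 20 3-(2-{(2S)-2-[(3E)-5-hydroxy-4-methylpent-3-en-1-yl]-2-methyl-2H-chromen-6-yl}ethyl)benzene-1,2-diol
Conditions: Bu4NF, AcOH, THF, 0 °C, argon
Reagents that add atoms: none
Why: fluoride cleavage of both aryl silyl ethers, buffered with acetic acid so that the free catechol is not exposed to base and air and the acid-sensitive chromene and allylic alcohol are left alone.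

**Compound list**
1 | geraniol, (2E)-3,7-dimethylocta-2,6-dien-1-ol | CC(C)=CCC/C(C)=C/CO | starting material
2 | [(2S,3S)-3-methyl-3-(4-methylpent-3-en-1-yl)oxiran-2-yl]methanol | CC(C)=CCC[C@]1(C)O[C@H]1CO | intermediate
3 | (2S,3R)-3-(chloromethyl)-2-methyl-2-(4-methylpent-3-en-1-yl)oxirane | CC(C)=CCC[C@]1(C)O[C@H]1CCl | intermediate
4 | dilithium (3S)-3,7-dimethyloct-6-en-1-yn-1-id-3-olate | [Li+].[Li+].[C-]#C[C@@](C)([O-])CCC=C(C)C | intermediate
5 | (3S)-3,7-dimethyloct-6-en-1-yn-3-ol | CC(C)=CCC[C@](C)(O)C#C | intermediate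
6 | bis(4-bromophenyl)iodonium trifluoromethanesulfonate | Brc1ccc(cc1)[I+]c1ccc(Br)cc1.[O-]S(=O)(=O)C(F)(F)F | starting material
7 | sodium (3S)-3,7-dimethyloct-6-en-1-yn-3-olate | CC(C)=CCC[C@](C)([O-])C#C.[Na+] | intermediate
8 | 1-bromo-4-{[(3S)-3,7-dimethyloct-6-en-1-yn-3-yl]oxy}benzene | CC(C)=CCC[C@](C)(Oc1ccc(Br)cc1)C#C | intermediate
9 | 3-[(3S)-3-(4-bromophenoxy)-3-methylpent-4-yn-1-yl]-5,5-dimethyl-1,2,4-trioxolane (both epimers at the ring CH) | CC1(C)OOC(CC[C@](C)(Oc2ccc(Br)cc2)C#C)O1 | intermediate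
10 | (4S)-4-(4-bromophenoxy)-4-methylhex-5-ynal | O=CCC[C@](C)(Oc1ccc(Br)cc1)C#C | intermediate
11 | ethyl 2-(triphenyl-λ5-phosphanylidene)propanoate | CCOC(=O)C(C)=P(c1ccccc1)(c1ccccc1)c1ccccc1 | starting material
12 | ethyl (2E,6S)-6-(4-bromophenoxy)-2,6-dimethyloct-2-en-7-ynoate | CCOC(=O)/C(C)=C/CC[C@](C)(Oc1ccc(Br)cc1)C#C | intermediate
13 | ethyl (2E)-5-[(2S)-6-bromo-2-methyl-2H-chromen-2-yl]-2-methylpent-2-enoate | CCOC(=O)/C(C)=C/CC[C@@]1(C)C=Cc2cc(Br)ccc2O1 | intermediate
14 | 2,3-dihydroxybenzaldehyde | O=Cc1cccc(O)c1O | starting material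
15 | 2,3-bis[(triisopropylsilyl)oxy]benzaldehyde | O=Cc1cccc(O[Si](C(C)C)(C(C)C)C(C)C)c1O[Si](C(C)C)(C(C)C)C(C)C | intermediate
16 | 1-ethenyl-2,3-bis[(triisopropylsilyl)oxy]benzene | C=Cc1cccc(O[Si](C(C)C)(C(C)C)C(C)C)c1O[Si](C(C)C)(C(C)C)C(C)C | intermediate
17 | 9-(2-{2,3-bis[(triisopropylsilyl)oxy]phenyl}ethyl)-9-borabicyclo[3.3.1]nonane | CC(C)[Si](C(C)C)(C(C)C)Oc1cccc(CCB2C3CCCC2CCC3)c1O[Si](C(C)C)(C(C)C)C(C)C | intermediate
18 | ethyl (2E)-5-[(2S)-6-(2-{2,3-bis[(triisopropylsilyl)oxy]phenyl}ethyl)-2-methyl-2H-chromen-2-yl]-2-methylpent-2-enoate | CCOC(=O)/C(C)=C/CC[C@@]1(C)C=Cc2cc(CCc3cccc(O[Si](C(C)C)(C(C)C)C(C)C)c3O[Si](C(C)C)(C(C)C)C(C)C)ccc2O1 | intermediate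
19 | (2E)-5-[(2S)-6-(2-{2,3-bis[(triisopropylsilyl)oxy]phenyl}ethyl)-2-methyl-2H-chromen-2-yl]-2-methylpent-2-en-1-ol | C/C(=C\CC[C@@]1(C)C=Cc2cc(CCc3cccc(O[Si](C(C)C)(C(C)C)C(C)C)c3O[Si](C(C)C)(C(C)C)C(C)C)ccc2O1)CO | intermediate
20 | 3-(2-{(2S)-2-[(3E)-5-hydroxy-4-methylpent-3-en-1-yl]-2-methyl-2H-chromen-6-yl}ethyl)benzene-1,2-diol | C/C(=C\CC[C@@]1(C)C=Cc2cc(CCc3cccc(O)c3O)ccc2O1)CO | target

**Step count**
Total: 12 steps. Longest linear sequence: 10 steps (steps 1–7, then 10–12).

**Steps most likely to fail**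

Step 7. Risk: partial ionisation of the tertiary propargylic C–O bond at cationic gold, which would erode enantiopurity, or competing 5-exo closure. The fallback closes the pyran ring at C3=C4 by olefin metathesis, again without breaking C2–O. It sets out from 5 and comes back at 19. Alkoxide 7, made from 5 as in step 4, should undergo nucleophilic aromatic substitution on 5-bromo-2-fluorobenzaldehyde (DMF, 0 °C) to give 5-bromo-2-{[(3S)-3,7-dimethyloct-6-en-1-yn-3-yl]oxy}benzaldehyde F1. Semihydrogenation of the alkyne (H2, Pd/CaCO3 poisoned with Pb(OAc)2, quinoline, EtOAc) should give 5-bromo-2-{[(3S)-3,7-dimethylocta-1,6-dien-3-yl]oxy}benzaldehyde F2. Wittig methylenation (Ph3P=CH2, THF) should give 4-bromo-1-{[(3S)-3,7-dimethylocta-1,6-dien-3-yl]oxy}-2-ethenylbenzene F3. Ring-closing metathesis with the second-generation Grubbs catalyst (H2IMes)(PCy3)Cl2Ru=CHPh (CH2Cl2, 40 °C) should initiate at the styrene and close onto the neighbouring vinyl group to give (2S)-6-bromo-2-methyl-2-(4-methylpent-3-en-1-yl)-2H-chromene F4. Allylic oxidation of the E methyl group (SeO2 cat., t-BuOOH, CH2Cl2; the chromene alkene has no allylic hydrogen) should give (2E)-5-[(2S)-6-bromo-2-methyl-2H-chromen-2-yl]-2-methylpent-2-en-1-ol F5 together with some (2E)-5-[(2S)-6-bromo-2-methyl-2H-chromen-2-yl]-2-methylpent-2-enal F6, which NaBH4 returns to F5. B-alkyl Suzuki coupling of F5 with 17 under the conditions of step 10 should then give 19.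

Step 4. Risk: sluggish attack of the hindered tertiary alkoxide on the iodonium salt, with base-induced decomposition of the salt taking over. The fallback uses nucleophilic aromatic substitution on an activated fluoroarene, sets out from 5 and comes back at 8. Alkoxide 7 and 1-fluoro-4-nitrobenzene (DMF, 0 °C) should give 1-{[(3S)-3,7-dimethyloct-6-en-1-yn-3-yl]oxy}-4-nitrobenzene F7. Reduction with Fe powder and NH4Cl (EtOH/H2O, 60 °C) should give 4-{[(3S)-3,7-dimethyloct-6-en-1-yn-3-yl]oxy}aniline F8. Sandmeyer bromination (t-BuONO, CuBr2, MeCN, 0 °C → rt) through 4-{[(3S)-3,7-dimethyloct-6-en-1-yn-3-yl]oxy}benzenediazonium bromide F9 should give 8.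

Step 10. Risk: slow oxidative addition and transmetalation at the electron-rich bromoarene with competing protodeboronation, or base-induced loss of an aryl silyl ether. The fallback is a base-free Negishi coupling, sets out from 17 and comes back at 18. Oxidation of 17 with NaBO3·4H2O should give 2-{2,3-bis[(triisopropylsilyl)oxy]phenyl}ethan-1-ol F10. Iodination (I2, PPh3, imidazole, CH2Cl2) should give 1-(2-iodoethyl)-2,3-bis[(triisopropylsilyl)oxy]benzene F11. Zinc insertion (Zn dust, LiCl, THF) should give (2-{2,3-bis[(triisopropylsilyl)oxy]phenyl}ethyl)zinc iodide F12, and its coupling with 13 (Pd(OAc)2, SPhos, THF, rt → 50 °C) should give 18.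

**Further compounds**
F1 | step 7 | 5-bromo-2-{[(3S)-3,7-dimethyloct-6-en-1-yn-3-yl]oxy}benzaldehyde | CC(C)=CCC[C@](C)(Oc1ccc(Br)cc1C=O)C#C
F2 | step 7 | 5-bromo-2-{[(3S)-3,7-dimethylocta-1,6-dien-3-yl]oxy}benzaldehyde | CC(C)=CCC[C@](C)(Oc1ccc(Br)cc1C=O)C=C
F3 | step 7 | 4-bromo-1-{[(3S)-3,7-dimethylocta-1,6-dien-3-yl]oxy}-2-ethenylbenzene | CC(C)=CCC[C@](C)(Oc1ccc(Br)cc1C=C)C=C
F4 | step 7 | (2S)-6-bromo-2-methyl-2-(4-methylpent-3-en-1-yl)-2H-chromene | CC(C)=CCC[C@@]1(C)C=Cc2cc(Br)ccc2O1
F5 | step 7 | (2E)-5-[(2S)-6-bromo-2-methyl-2H-chromen-2-yl]-2-methylpent-2-en-1-ol | C/C(=C\CC[C@@]1(C)C=Cc2cc(Br)ccc2O1)CO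
F6 | step 7 | (2E)-5-[(2S)-6-bromo-2-methyl-2H-chromen-2-yl]-2-methylpent-2-enal | C/C(=C\CC[C@@]1(C)C=Cc2cc(Br)ccc2O1)C=O
F7 | step 4 | 1-{[(3S)-3,7-dimethyloct-6-en-1-yn-3-yl]oxy}-4-nitrobenzene | CC(C)=CCC[C@](C)(Oc1ccc([N+](=O)[O-])cc1)C#C
F8 | step 4 | 4-{[(3S)-3,7-dimethyloct-6-en-1-yn-3-yl]oxy}aniline | CC(C)=CCC[C@](C)(Oc1ccc(N)cc1)C#C
F9 | step 4 | 4-{[(3S)-3,7-dimethyloct-6-en-1-yn-3-yl]oxy}benzenediazonium bromide | CC(C)=CCC[C@](C)(Oc1ccc([N+]#N)cc1)C#C.[Br-]
F10 | step 10 | 2-{2,3-bis[(triisopropylsilyl)oxy]phenyl}ethan-1-ol | OCCc1cccc(O[Si](C(C)C)(C(C)C)C(C)C)c1O[Si](C(C)C)(C(C)C)C(C)C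
F11 | step 10 | 1-(2-iodoethyl)-2,3-bis[(triisopropylsilyl)oxy]benzene | ICCc1cccc(O[Si](C(C)C)(C(C)C)C(C)C)c1O[Si](C(C)C)(C(C)C)C(C)C
F12 | step 10 | (2-{2,3-bis[(triisopropylsilyl)oxy]phenyl}ethyl)zinc iodide | I[Zn]CCc1cccc(O[Si](C(C)C)(C(C)C)C(C)C)c1O[Si](C(C)C)(C(C)C)C(C)C
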